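The route rests on cutting the lactone ring (C1, O2, C3, C4, C4a, C8a) at C4–C4a and O2–C3: C3/C4 is then the terminal double bond of a 1,3-diene and C4a/C8a an ortho-iodobenzoic acid. The key step, an enantioselective palladium-catalysed heteroannulation, joins them in one operation: the aryl group adds to the diene CH2 (C4) and the neighbouring carboxylate closes onto the allyl terminus (C3), which is set under ligand control. The precursors are 3,6-bis(benzyloxy)-2-iodobenzoic acid and the benzyl succinate of (2S,4E)-hepta-4,6-dien-2-ol, made from (S)-propylene oxide. A single hydrogenation then saturates the leftover alkene and removes all three benzyl groups.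

Key step: step 6

Assumption: the sense of induction of the phosphoramidite ligand in step 6 cannot be predicted with certainty for a carboxylate nucleophile; a first run settles which antipode is taken, namely the one leading to the (3S)-alkenyl lactone 13.

Step 1
Reactants: 1 (S)-propylene oxide; 2 lithium acetylide–ethylenediamine complex
Product: 3 (2S)-pent-4-yn-2-ol
Conditions: LiC≡CH·H2NCH2CH2NH2 (1.2 equiv), DMSO, 0 °C to rt; H2O quench
Reagents that add atoms: none
Why: SN2 opening of the epoxide by the acetylide at the unsubstituted CH2 leaves the C–O bond of the stereocentre untouched, so the (S) configuration is carried over.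

Step 2
Reactants: 3 (2S)-pent-4-yn-2-ol; 4 vinyl bromide
Product: 6 (2S,4E)-hepta-4,6-dien-2-ol, via alkenylzirconocene chloride 5 (not isolated)
Conditions: Cp2Zr(H)Cl (2.2 equiv), THF, 0 °C to rt; then CH2=CHBr, Pd(PPh3)4 (5 mol %), ZnCl2 (20 mol %), rt
Reagents that add atoms: none
Why: Hydrozirconation adds Zr–H syn with zirconium at the terminal carbon (the first equivalent of Cp2Zr(H)Cl is spent on the hydroxyl group), and the Negishi-type palladium-catalysed coupling with vinyl bromide retains the alkene geometry, so the (E)-diene should result with the carbinol centre untouched.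

Step 3
Reactants: 6 (2S,4E)-hepta-4,6-dien-2-ol; 7 4-(benzyloxy)-4-oxobutanoic acid (monobenzyl succinate)
Product: 8 benzyl (2S,4E)-hepta-4,6-dien-2-yl butanedioate
Conditions: EDC·HCl (1.3 equiv), DMAP (10 mol %), CH2Cl2, 0 °C to rt
Reagents that add atoms: none
Why: Steglich-type carbodiimide esterification acylates the secondary alcohol without touching the C–O bond of the stereocentre or the diene.

Step 4
Reactants: 9 1,4-bis(benzyloxy)benzene
Product: 10 1,4-bis(benzyloxy)-2-iodobenzene
Conditions: N-iodosuccinimide (1.05 equiv), CF3CO2H (30 mol %), MeCN, rt, dark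
Reagents that add atoms: N-iodosuccinimide, O=C1CCC(=O)N1I
Why: Electrophilic aromatic iodination takes place on the dialkoxy ring, which is far more electron-rich than the benzyl rings and has four equivalent free positions, so a single mono-iodide should form.

Step 5
Reactants: 10 1,4-bis(benzyloxy)-2-iodobenzene
Product: 12 3,6-bis(benzyloxy)-2-iodobenzoic acid, via aryllithium 11 (not isolated)
Conditions: LiN(iPr)2 (1.15 equiv), THF, −78 °C; then CO2, −78 °C to rt; aq HCl
Reagents that add atoms: carbon dioxide, O=C=O
Why: Directed ortho-metalation removes the C–H bond flanked by iodine and a benzyloxy group, the most acidic one, at −78 °C where the ortho-iodoaryllithium should survive long enough to be carboxylated.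

Step 6
Reactants: 12 3,6-bis(benzyloxy)-2-iodobenzoic acid; 8 benzyl (2S,4E)-hepta-4,6-dien-2-yl butanedioate
Product: 13 benzyl (2S,4E)-5-[(3S)-5,8-bis(benzyloxy)-1-oxo-3,4-dihydro-1H-isochromen-3-yl]pent-4-en-2-yl butanedioate
Conditions: Pd(OAc)2 (5 mol %), enantiopure (1,1'-binaphthalene-2,2'-diyl) N,N-bis(1-phenylethyl)phosphoramidite (12 mol %; the diastereomer with the axis opposite in descriptor to both phenylethyl centres, in whichever series gives 13), K3PO4 (2.5 equiv), 1,4-dioxane, 60 °C
Reagents that add atoms: none
Why: Zerovalent palladium inserts into the C–I bond of 12, the arylpalladium carbopalladates the terminal double bond of 8 with the aryl group going to the CH2 terminus (the C4–C4a bond), and the resulting syn η3-allylpalladium is captured at its near terminus by the ortho carboxylate (the O2–C3 bond), which releases zerovalent palladium. The closest known reaction type is the Larock heteroannulation of 1,3-dienes by ortho-functionalised aryl iodides (Heck insertion followed by Tsuji–Trost-type C–O bond formation), which is known for ortho-iodobenzoic acids, and ligand-controlled enantioselective versions with BINOL phosphoramidites are known for the related ortho-iodo anilines, phenols and benzyl alcohols. The lactone ring closes by 6-exo attack of the carboxylate oxygen on the allyl terminus, the alternative closure at the far terminus being an unfavourable eight-membered ring. The new C3 stereocentre is under catalyst control, the chiral phosphoramidite on palladium choosing the face of the diene that inserts, while the C2' centre is too remote to bias it and the (E)-alkene follows from the syn allyl geometry. The step needs regioselective insertion, secured by the unsubstituted diene terminus and the stabilised allyl that results, and fast C–O closure over β-hydride elimination, secured by the carboxylate held ortho to the reacting carbon; the two esters and the benzyl ethers are inert under these conditions.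

Step 7
Reactants: 13 benzyl (2S,4E)-5-[(3S)-5,8-bis(benzyloxy)-1-oxo-3,4-dihydro-1H-isochromen-3-yl]pent-4-en-2-yl butanedioate
Product: 14 aspergimarin B
Conditions: H2 (1 atm), 10% Pd/C, EtOAc, rt
Reagents that add atoms: none
Why: Heterogeneous hydrogenation saturates the disubstituted alkene and hydrogenolyses the two aryl benzyl ethers and the benzyl ester without touching either stereocentre, the C3 descriptor changing from S to R only because the CIP priorities change when the alkenyl group becomes alkyl.

Compound list
1 | (S)-propylene oxide [(2S)-2-methyloxirane] | C[C@H]1CO1 | starting material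
2 | lithium acetylide–ethylenediamine complex | [Li]C#C.NCCN | starting material
3 | (2S)-pent-4-yn-2-ol | C[C@H](O)CC#C | intermediate
4 | vinyl bromide | C=CBr | starting material
5 | (E)-alkenylzirconocene chloride from 3, hydroxyl bound as zirconocene chloride alkoxide | C[C@H](O[Zr](Cl)(C1C=CC=C1)C1C=CC=C1)C/C=C/[Zr](Cl)(C1C=CC=C1)C1C=CC=C1 | intermediate
6 | (2S,4E)-hepta-4,6-dien-2-ol | C[C@H](O)C/C=C/C=C | intermediate
7 | 4-(benzyloxy)-4-oxobutanoic acid (monobenzyl succinate) | OC(=O)CCC(=O)OCc1ccccc1 | starting material
8 | benzyl (2S,4E)-hepta-4,6-dien-2-yl butanedioate | C[C@@H](C/C=C/C=C)OC(=O)CCC(=O)OCc1ccccc1 | intermediate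
9 | 1,4-bis(benzyloxy)benzene | c1ccc(COc2ccc(OCc3ccccc3)cc2)cc1 | starting material
10 | 1,4-bis(benzyloxy)-2-iodobenzene | Ic1cc(OCc2ccccc2)ccc1OCc1ccccc1 | intermediate
11 | 3,6-bis(benzyloxy)-2-iodophenyllithium | [Li]c1c(I)c(OCc2ccccc2)ccc1OCc1ccccc1 | intermediate
12 | 3,6-bis(benzyloxy)-2-iodobenzoic acid | OC(=O)c1c(I)c(OCc2ccccc2)ccc1OCc1ccccc1 | intermediate
13 | benzyl (2S,4E)-5-[(3S)-5,8-bis(benzyloxy)-1-oxo-3,4-dihydro-1H-isochromen-3-yl]pent-4-en-2-yl butanedioate | C[C@@H](C/C=C/[C@@H]1Cc2c(OCc3ccccc3)ccc(OCc3ccccc3)c2C(=O)O1)OC(=O)CCC(=O)OCc1ccccc1 | intermediate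
14 | aspergimarin B, 4-{[(2S)-5-[(3R)-5,8-dihydroxy-1-oxo-3,4-dihydro-1H-isochromen-3-yl]pentan-2-yl]oxy}-4-oxobutanoic acid | C[C@@H](CCC[C@@H]1Cc2c(O)ccc(O)c2C(=O)O1)OC(=O)CCC(=O)O | target

Total step count: 7. Longest linear sequence: 5 steps (steps 1, 2, 3, 6 and 7).

Steps most likely to fail

Step 6. The carbopalladation may discriminate poorly between the two diene faces, since the carboxylate is the least precedented nucleophile for the enantioselective variant and the C2' centre is too remote to help. The C3 configuration may also erode through reversible ionisation of the allylic lactone by zerovalent palladium. Either way the C3 epimers would be hard to separate. The fallback sets out from 1, 7 and 10 and comes back at 14; it sets C3 by reagent control before the ring is made and avoids the alkene altogether, at the price that the ring oxygen then comes from an oxirane. CuI-catalysed opening of 1 with but-3-enylmagnesium bromide should give (2S)-hept-6-en-2-ol F1, and esterification with 7 (EDC, DMAP) benzyl (2S)-hept-6-en-2-yl butanedioate F2. Epoxidation with mCPBA should give benzyl (2S)-5-(oxiran-2-yl)pentan-2-yl butanedioate F3 as both oxirane epimers. Hydrolytic kinetic resolution (0.55 equiv H2O) with the antipode of the trivalent cobalt complex (salen)Co(OAc) that leaves the (R)-oxirane (salen = N,N'-bis(3,5-di-tert-butylsalicylidene)cyclohexane-1,2-diamine dianion) should give benzyl (2S)-5-[(2R)-oxiran-2-yl]pentan-2-yl butanedioate F4. Hydroxycarbonylation of 10 (CO, Pd(OAc)2, Xantphos, K2CO3, H2O/DMF) should give 2,5-bis(benzyloxy)benzoic acid F5. Its only ortho C–H bond is then alkylated by F4 at the CH2 terminus under Pd(OAc)2 and N-acetyl-tert-leucine catalysis (KOAc, (CF3)2CHOH, 75 °C), with lactonisation in the same flask and retention at the oxirane stereocentre, to give benzyl (2S)-5-[(3R)-5,8-bis(benzyloxy)-1-oxo-3,4-dihydro-1H-isochromen-3-yl]pentan-2-yl butanedioate F6. Hydrogenolysis as in step 7 gives 14.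

Step 7. Hydrogenolysis of the allylic C3–O2 bond on the palladium surface may compete with saturation of the alkene and open the lactone. The fallback sets out from 13 and comes back at 14. The alkene is first reduced without a metal surface by diimide (2-nitrobenzenesulfonyl hydrazide, Et3N, CH2Cl2, rt) to give benzyl (2S)-5-[(3R)-5,8-bis(benzyloxy)-1-oxo-3,4-dihydro-1H-isochromen-3-yl]pentan-2-yl butanedioate F7, the same compound as F6. With no allylic C–O bond left, hydrogenolysis (H2, 10% Pd/C, EtOAc) then gives 14.

Step 5. The ortho-iodoaryllithium may lose LiI to give an aryne, iodine may scramble between aryllithiums, or the amide base may deprotonate a benzylic position of the ethers. The fallback sets out from 10 and comes back at 12; iodine is introduced last as an electrophile, so no ortho-haloaryl anion is needed. Iodine–magnesium exchange on 10 (iPrMgCl·LiCl, THF, 0 °C) gives 2,5-bis(benzyloxy)phenylmagnesium chloride F8, and a Boc2O quench gives tert-butyl 2,5-bis(benzyloxy)benzoate F9. Magnesiation with TMPMgCl·LiCl (TMP = 2,2,6,6-tetramethylpiperidide) at the position flanked by the ester and a benzyloxy group gives tert-butyl 3,6-bis(benzyloxy)-2-(chloromagnesio)benzoate F10, and I2 gives tert-butyl 3,6-bis(benzyloxy)-2-iodobenzoate F11. CF3CO2H in CH2Cl2 at 0 °C then removes the tert-butyl group to give 12.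

Further compounds
F1 | step 6 | (2S)-hept-6-en-2-ol | C[C@H](O)CCCC=C
F2 | step 6 | benzyl (2S)-hept-6-en-2-yl butanedioate | C[C@@H](CCCC=C)OC(=O)CCC(=O)OCc1ccccc1
F3 | step 6 | benzyl (2S)-5-(oxiran-2-yl)pentan-2-yl butanedioate, both oxirane epimers | C[C@@H](CCCC1CO1)OC(=O)CCC(=O)OCc1ccccc1
F4 | step 6 | benzyl (2S)-5-[(2R)-oxiran-2-yl]pentan-2-yl butanedioate | C[C@@H](CCC[C@@H]1CO1)OC(=O)CCC(=O)OCc1ccccc1
F5 | step 6 | 2,5-bis(benzyloxy)benzoic acid | OC(=O)c1cc(OCc2ccccc2)ccc1OCc1ccccc1
F6 | step 6 | benzyl (2S)-5-[(3R)-5,8-bis(benzyloxy)-1-oxo-3,4-dihydro-1H-isochromen-3-yl]pentan-2-yl butanedioate | C[C@@H](CCC[C@@H]1Cc2c(OCc3ccccc3)ccc(OCc3ccccc3)c2C(=O)O1)OC(=O)CCC(=O)OCc1ccccc1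
F7 | step 7 | benzyl (2S)-5-[(3R)-5,8-bis(benzyloxy)-1-oxo-3,4-dihydro-1H-isochromen-3-yl]pentan-2-yl butanedioate | C[C@@H](CCC[C@@H]1Cc2c(OCc3ccccc3)ccc(OCc3ccccc3)c2C(=O)O1)OC(=O)CCC(=O)OCc1ccccc1
F8 | step 5 | 2,5-bis(benzyloxy)phenylmagnesium chloride | Cl[Mg]c1cc(OCc2ccccc2)ccc1OCc1ccccc1
F9 | step 5 | tert-butyl 2,5-bis(benzyloxy)benzoate | CC(C)(C)OC(=O)c1cc(OCc2ccccc2)ccc1OCc1ccccc1
F10 | step 5 | tert-butyl 3,6-bis(benzyloxy)-2-(chloromagnesio)benzoate | CC(C)(C)OC(=O)c1c([Mg]Cl)c(OCc2ccccc2)ccc1OCc1ccccc1
F11 | step 5 | tert-butyl 3,6-bis(benzyloxy)-2-iodobenzoate | CC(C)(C)OC(=O)c1c(I)c(OCc2ccccc2)ccc1OCc1ccccc1
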